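## Retrosynthetic overview

- The strategy rests on the C2'' secondary carbinol (R) lying next to the C3''=C4'' methylene in the four-carbon chain on C6 of ring A. This unit is the 1,3-transposed form of a primary E allylic alcohol (C4''–OH, C2''=C3'').
- Target ⇐ desilylation ⇐ zinc-induced opening of a 2,3-epoxy iodide (C3''–O broken, C2''–O kept) ⇐ iodination of the 2R,3R epoxy alcohol.
- Epoxy alcohol ⇐ titanium/tartrate epoxidation of the E allylic alcohol on the tris-silylated isoflavone (C2''–O and C3''–O formed together).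
- E allylic alcohol ⇐ 1,2-reduction of the enal ⇐ cross-metathesis of a C6 allyl group with methacrolein ⇐ Claisen shift of the C5 allyl ether of 7,4'-bis-silylated genistein.
- Ring order: rings A, C and B come intact from genistein; the only ring made is the oxirane (step 7), which is opened again in step 9.

Key step: step 7

Remark on the chemistry: isoflavone numbering is used (ring A = C5–C8, ring C = the pyranone, ring B = the 4'-oxygenated phenyl; side chain C1''–C4'' with the methyl on C3''). The C5 hydroxyl is etherified with allyl alcohol under Mitsunobu conditions, not with allyl bromide and carbonate, so that the aryl silyl ethers never meet base.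

## Route

Step 1
Reactants: 1 genistein
Product: 2 5-hydroxy-7-(triisopropylsilyloxy)-3-[4-(triisopropylsilyloxy)phenyl]-4H-chromen-4-one
Conditions: TIPSCl (2.3 equiv), imidazole, DMF, 0 → 23 °C
Reagents that add atoms: triisopropylsilyl chloride, CC(C)[Si](Cl)(C(C)C)C(C)C
Why: Imidazole-promoted silyl ether formation should take the two acidic, unhindered phenols at C7 and C4', while the C5 hydroxyl, hydrogen-bonded to the C4 carbonyl, stays free.

Step 2
Reactants: 2 7,4'-bis-silylated genistein; 3 allyl alcohol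
Product: 4 5-(allyloxy)-7-(triisopropylsilyloxy)-3-[4-(triisopropylsilyloxy)phenyl]-4H-chromen-4-one
Conditions: PPh3, DIAD, THF, 0 → 23 °C
Reagents that add atoms: none
Why: Mitsunobu etherification is an established way to alkylate the chelated C5 hydroxyl of flavonoids with primary allylic alcohols, and its neutral conditions leave aryl silyl ethers alone.

Step 3
Reactants: 4 5-O-allyl ether
Product: 6 6-allyl-5-hydroxy-7-(triisopropylsilyloxy)-3-[4-(triisopropylsilyloxy)phenyl]-4H-chromen-4-one, via C6-allyl cyclohexadienone 5 (not isolated)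
Conditions: PhNEt2, 200 °C, sealed tube, argon
Reagents that add atoms: none
Why: The aromatic Claisen rearrangement ([3,3]-sigmatropic shift) can only reach C6, the one free ortho position, and the amine solvent should speed tautomerisation of dienone 5 to the phenol before a Cope shift to C8 competes.

Step 4
Reactants: 6 6-allyl-5-hydroxy compound
Product: 7 6-allyl-5-(tert-butyldimethylsilyloxy)-7-(triisopropylsilyloxy)-3-[4-(triisopropylsilyloxy)phenyl]-4H-chromen-4-one
Conditions: TBSOTf, 2,6-lutidine, CH2Cl2, 0 → 23 °C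
Reagents that add atoms: tert-butyldimethylsilyl trifluoromethanesulfonate, CC(C)(C)[Si](C)(C)OS(=O)(=O)C(F)(F)F
Why: Silylation with a silyl triflate and a hindered pyridine base is strong enough to cap a hydrogen-bonded, doubly flanked phenol, which removes the C5-hydroxy/C4-keto chelating site before titanium is used.

Step 5
Reactants: 7 tris-silylated 6-allyl isoflavone; 8 methacrolein (10 equiv)
Product: 9 (E)-2-methyl-4-{5-(tert-butyldimethylsilyloxy)-4-oxo-7-(triisopropylsilyloxy)-3-[4-(triisopropylsilyloxy)phenyl]-4H-chromen-6-yl}but-2-enal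
Conditions: second-generation Grubbs catalyst (H2IMes)(PCy3)Cl2Ru=CHPh (5 mol %), 1,4-benzoquinone (10 mol %), CH2Cl2, 40 °C
Reagents that add atoms: none
Why: Olefin cross-metathesis of a terminal allyl arene with excess methacrolein should give the conjugated trisubstituted enal with E geometry under thermodynamic control, the electron-poor C2=C3 bond of ring C staying out and the quinone suppressing allyl-to-propenyl isomerisation.

Step 6
Reactants: 9 E enal
Product: 10 6-[(E)-4-hydroxy-3-methylbut-2-enyl]-5-(tert-butyldimethylsilyloxy)-7-(triisopropylsilyloxy)-3-[4-(triisopropylsilyloxy)phenyl]-4H-chromen-4-one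
Conditions: NaBH4, CeCl3·7H2O, MeOH/THF, −40 °C
Reagents that add atoms: none
Why: Luche reduction should deliver hydride 1,2 to the aldehyde, which is far more electrophilic than the vinylogous-ester carbonyl of ring C, and it keeps the E double bond on which the enantiopurity of step 7 depends.

Step 7
Reactants: 10 E allylic alcohol
Product: 11 [(2R,3R)-2-methyl-3-({5-(tert-butyldimethylsilyloxy)-4-oxo-7-(triisopropylsilyloxy)-3-[4-(triisopropylsilyloxy)phenyl]-4H-chromen-6-yl}methyl)oxiran-2-yl]methanol
Conditions: Ti(OiPr)4 (0.3 equiv), D-(−)-diethyl tartrate (0.36 equiv), tBuOOH (2 equiv, decane), 4 Å MS, CH2Cl2, −20 °C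
Reagents that add atoms: tert-butyl hydroperoxide, CC(C)(C)OO
Why: The primary allylic alkoxide and tert-butyl peroxide are bound to the dimeric titanium tartrate, and the peroxide oxygen is handed to the C2''=C3'' bond in one concerted step (Sharpless asymmetric epoxidation; closest precedent: E-2-methyl-2-alken-1-ols, a reliable trisubstituted substrate class). The oxirane closes by formation of the C2''–O and C3''–O bonds at the same time on one alkene face, a [2+1] oxygen-atom transfer with no open-chain intermediate, so the E geometry is carried into the trans arrangement of CH2OH and CH2Ar. Both new centres are fixed by the ligand: L-(+)-tartrate leads E allylic alcohols of this substitution pattern into the 2S,3S series, so the mirror-image D-(−)-diethyl tartrate should give the 2R,3R oxirane, whose CH–O carbon (the later C2'') already has the target configuration. The step needs chemoselectivity for the side-chain alkene and enantioface selectivity; the first is secured because only this alkene carries a titanium-binding hydroxyl (the C2=C3 bond of ring C is electron-poor and undirected), the second because all three phenols, including the chelating C5 oxygen, are silylated and cannot compete for titanium. Molecular sieves should keep the catalyst turning over and limit opening of the product by isopropoxide.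

Step 8
Reactants: 11 2R,3R epoxy alcohol
Product: 12 (2S,3R)-2-(iodomethyl)-2-methyl-3-({5-(tert-butyldimethylsilyloxy)-4-oxo-7-(triisopropylsilyloxy)-3-[4-(triisopropylsilyloxy)phenyl]-4H-chromen-6-yl}methyl)oxirane (same spatial arrangement as 11; the descriptor at the quaternary carbon changes only because CH2I outranks the ring carbon)
Conditions: I2, PPh3, imidazole, CH2Cl2, 0 °C
Reagents that add atoms: iodine, II
Why: Appel-type iodination converts the primary alcohol into the iodide under buffered conditions that should leave the oxirane and both stereocentres untouched.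

Step 9
Reactants: 12 epoxy iodide
Product: 13 6-[(2R)-2-hydroxy-3-methylbut-3-enyl]-5-(tert-butyldimethylsilyloxy)-7-(triisopropylsilyloxy)-3-[4-(triisopropylsilyloxy)phenyl]-4H-chromen-4-one
Conditions: Zn dust, EtOH, 60 °C; aq NH4Cl work-up
Reagents that add atoms: none
Why: Zinc inserts into the C–I bond and the organozinc undergoes β-elimination that opens the oxirane (reductive 1,3-transposition of a 2,3-epoxy iodide), breaking only the C3''–O bond, so the C3''=C4'' methylene appears and the C2''–O bond keeps its R configuration.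

Step 10
Reactants: 13 tris-silylated R allylic alcohol
Product: 14 5,7-dihydroxy-6-[(2R)-2-hydroxy-3-methylbut-3-enyl]-3-(4-hydroxyphenyl)-4H-chromen-4-one (target)
Conditions: Bu4NF, AcOH, THF, 0 → 23 °C
Reagents that add atoms: none
Why: Fluoride cleavage of the three aryl silyl ethers, buffered with acetic acid to protect the base-sensitive ring C, should free the triphenol without touching C2'' or the allylic alcohol.

## Compound list

1 | genistein | O=c1c(-c2ccc(O)cc2)coc2cc(O)cc(O)c12 | starting material
2 | 5-hydroxy-7-(triisopropylsilyloxy)-3-[4-(triisopropylsilyloxy)phenyl]-4H-chromen-4-one | Oc1cc(O[Si](C(C)C)(C(C)C)C(C)C)cc2occ(-c3ccc(O[Si](C(C)C)(C(C)C)C(C)C)cc3)c(=O)c12 | intermediate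
3 | allyl alcohol (prop-2-en-1-ol) | C=CCO | starting material
4 | 5-(allyloxy)-7-(triisopropylsilyloxy)-3-[4-(triisopropylsilyloxy)phenyl]-4H-chromen-4-one | C=CCOc1cc(O[Si](C(C)C)(C(C)C)C(C)C)cc2occ(-c3ccc(O[Si](C(C)C)(C(C)C)C(C)C)cc3)c(=O)c12 | intermediate
5 | 6-allyl-7-(triisopropylsilyloxy)-3-[4-(triisopropylsilyloxy)phenyl]-6H-chromene-4,5-dione (Claisen dienone, C6 unspecified) | C=CCC1C(=O)C2=C(C=C1O[Si](C(C)C)(C(C)C)C(C)C)OC=C(c1ccc(O[Si](C(C)C)(C(C)C)C(C)C)cc1)C2=O | intermediate
6 | 6-allyl-5-hydroxy-7-(triisopropylsilyloxy)-3-[4-(triisopropylsilyloxy)phenyl]-4H-chromen-4-one | C=CCc1c(O[Si](C(C)C)(C(C)C)C(C)C)cc2occ(-c3ccc(O[Si](C(C)C)(C(C)C)C(C)C)cc3)c(=O)c2c1O | intermediate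
7 | 6-allyl-5-(tert-butyldimethylsilyloxy)-7-(triisopropylsilyloxy)-3-[4-(triisopropylsilyloxy)phenyl]-4H-chromen-4-one | C=CCc1c(O[Si](C(C)C)(C(C)C)C(C)C)cc2occ(-c3ccc(O[Si](C(C)C)(C(C)C)C(C)C)cc3)c(=O)c2c1O[Si](C)(C)C(C)(C)C | intermediate
8 | methacrolein (2-methylprop-2-enal) | C=C(C)C=O | starting material
9 | (E)-2-methyl-4-(tris-silylated isoflavon-6-yl)but-2-enal | O=C/C(C)=C/Cc1c(O[Si](C(C)C)(C(C)C)C(C)C)cc2occ(-c3ccc(O[Si](C(C)C)(C(C)C)C(C)C)cc3)c(=O)c2c1O[Si](C)(C)C(C)(C)C | intermediate
10 | 6-[(E)-4-hydroxy-3-methylbut-2-enyl] tris-silylated isoflavone | OC/C(C)=C/Cc1c(O[Si](C(C)C)(C(C)C)C(C)C)cc2occ(-c3ccc(O[Si](C(C)C)(C(C)C)C(C)C)cc3)c(=O)c2c1O[Si](C)(C)C(C)(C)C | intermediate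
11 | [(2R,3R)-2-methyl-3-(tris-silylated isoflavon-6-ylmethyl)oxiran-2-yl]methanol | OC[C@@]1(C)O[C@@H]1Cc1c(O[Si](C(C)C)(C(C)C)C(C)C)cc2occ(-c3ccc(O[Si](C(C)C)(C(C)C)C(C)C)cc3)c(=O)c2c1O[Si](C)(C)C(C)(C)C | intermediate
12 | (2S,3R)-2-(iodomethyl)-2-methyl-3-(tris-silylated isoflavon-6-ylmethyl)oxirane | IC[C@@]1(C)O[C@@H]1Cc1c(O[Si](C(C)C)(C(C)C)C(C)C)cc2occ(-c3ccc(O[Si](C(C)C)(C(C)C)C(C)C)cc3)c(=O)c2c1O[Si](C)(C)C(C)(C)C | intermediate
13 | 6-[(2R)-2-hydroxy-3-methylbut-3-enyl] tris-silylated isoflavone | C=C(C)[C@H](O)Cc1c(O[Si](C(C)C)(C(C)C)C(C)C)cc2occ(-c3ccc(O[Si](C(C)C)(C(C)C)C(C)C)cc3)c(=O)c2c1O[Si](C)(C)C(C)(C)C | intermediate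
14 | 5,7-dihydroxy-6-[(2R)-2-hydroxy-3-methylbut-3-enyl]-3-(4-hydroxyphenyl)-4H-chromen-4-one | C=C(C)[C@H](O)Cc1c(O)cc2occ(-c3ccc(O)cc3)c(=O)c2c1O | target

## Step count

Total steps: 10. Longest linear sequence: 10 steps (1 → 14).

## Steps most likely to fail

**Step 7.** Oxygen transfer may be slow or poorly face-selective if the chromone carbonyl competes for titanium. The Lewis acid may also open the new oxirane through a neighbouring aryl silyl ether oxygen, with ring closure onto the side chain. The fallback sets out from 10 and replaces the metal-alkoxide epoxidation by the metal-free Shi epoxidation. It uses the D-fructose-derived ketone (1,2:4,5-di-O-isopropylidene-β-D-erythro-2,3-hexodiulo-2,6-pyranose), 2KHSO5·KHSO4·K2SO4, K2CO3, Bu4NHSO4, MeCN/dimethoxymethane/aqueous buffer, 0 °C. This ketone is known to give R,R epoxides from trans-disubstituted and E-trisubstituted alkenes, the same face as required here, so it should lead directly to 11, where the fallback rejoins the route. It makes no compound outside the list (F0).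

**Step 4.** Silylation of the hydrogen-bonded C5 hydroxyl, flanked by the allyl group and the C4 carbonyl, may stay incomplete. This activated silyl ether may also be lost later, for instance in methanol with CeCl3. The fallback sets out from 6 and caps C5 as an acetate.
- Ac2O, Et3N, DMAP in CH2Cl2 should give 6-allyl-7,4'-bis(triisopropylsilyloxy)isoflavon-5-yl acetate F1.
- The operations of steps 5 to 9 applied to it should lead through the E enal of the acetate series F2, the E allylic alcohol of the acetate series F3, the 2R,3R epoxy alcohol of the acetate series F4, the epoxy iodide of the acetate series F5 and the transposed R allylic alcohol of the acetate series F6.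
- Buffered Bu4NF should then remove the two silyl groups to give the C5 monoacetate of the target F7.
- K2CO3 in MeOH at 0 °C should cleave the acetate, and the fallback comes back to the route at 14.

**Step 3.** At 200 °C the dienone may undergo a further Cope shift that moves the allyl group to C8, or the silyl ethers may be lost. The fallback sets out from 2 (step 2 is then not needed) and forms the C6–C bond by cross-coupling. Iodination ortho to the free C5 hydroxyl with benzyltrimethylammonium dichloroiodate (BnMe3N+ ICl2−), CaCO3, CH2Cl2/MeOH, 23 °C should give 5-hydroxy-6-iodo-7,4'-bis(triisopropylsilyloxy)isoflavone F8. Stille coupling with allyltributylstannane (Bu3SnCH2CH=CH2), Pd(PPh3)4, DMF, 90 °C should then give 6, where the fallback rejoins the route.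

## Further compounds

F0 | step 7 | none | none
F1 | step 4 | 6-allyl-7,4'-bis(triisopropylsilyloxy)isoflavon-5-yl acetate | C=CCc1c(O[Si](C(C)C)(C(C)C)C(C)C)cc2occ(-c3ccc(O[Si](C(C)C)(C(C)C)C(C)C)cc3)c(=O)c2c1OC(C)=O
F2 | step 4 | 6-[(E)-3-methyl-4-oxobut-2-enyl]-7,4'-bis(triisopropylsilyloxy)isoflavon-5-yl acetate | O=C/C(C)=C/Cc1c(O[Si](C(C)C)(C(C)C)C(C)C)cc2occ(-c3ccc(O[Si](C(C)C)(C(C)C)C(C)C)cc3)c(=O)c2c1OC(C)=O
F3 | step 4 | 6-[(E)-4-hydroxy-3-methylbut-2-enyl]-7,4'-bis(triisopropylsilyloxy)isoflavon-5-yl acetate | OC/C(C)=C/Cc1c(O[Si](C(C)C)(C(C)C)C(C)C)cc2occ(-c3ccc(O[Si](C(C)C)(C(C)C)C(C)C)cc3)c(=O)c2c1OC(C)=O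
F4 | step 4 | 6-{[(2R,3R)-3-(hydroxymethyl)-3-methyloxiran-2-yl]methyl}-7,4'-bis(triisopropylsilyloxy)isoflavon-5-yl acetate | OC[C@@]1(C)O[C@@H]1Cc1c(O[Si](C(C)C)(C(C)C)C(C)C)cc2occ(-c3ccc(O[Si](C(C)C)(C(C)C)C(C)C)cc3)c(=O)c2c1OC(C)=O
F5 | step 4 | 6-{[(2R,3S)-3-(iodomethyl)-3-methyloxiran-2-yl]methyl}-7,4'-bis(triisopropylsilyloxy)isoflavon-5-yl acetate | IC[C@@]1(C)O[C@@H]1Cc1c(O[Si](C(C)C)(C(C)C)C(C)C)cc2occ(-c3ccc(O[Si](C(C)C)(C(C)C)C(C)C)cc3)c(=O)c2c1OC(C)=O
F6 | step 4 | 6-[(2R)-2-hydroxy-3-methylbut-3-enyl]-7,4'-bis(triisopropylsilyloxy)isoflavon-5-yl acetate | C=C(C)[C@H](O)Cc1c(O[Si](C(C)C)(C(C)C)C(C)C)cc2occ(-c3ccc(O[Si](C(C)C)(C(C)C)C(C)C)cc3)c(=O)c2c1OC(C)=O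
F7 | step 4 | 7-hydroxy-6-[(2R)-2-hydroxy-3-methylbut-3-enyl]-3-(4-hydroxyphenyl)-4-oxo-4H-chromen-5-yl acetate | C=C(C)[C@H](O)Cc1c(O)cc2occ(-c3ccc(O)cc3)c(=O)c2c1OC(C)=O
F8 | step 3 | 5-hydroxy-6-iodo-7-(triisopropylsilyloxy)-3-[4-(triisopropylsilyloxy)phenyl]-4H-chromen-4-one | Oc1c(I)c(O[Si](C(C)C)(C(C)C)C(C)C)cc2occ(-c3ccc(O[Si](C(C)C)(C(C)C)C(C)C)cc3)c(=O)c12
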